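C1' is the CH2 on C2 and the side chain runs to C32'. Ring A is the arene and ring B the dihydropyran. The retrosynthesis cuts C12'–C13' first, then C11'=C12', C4–C4a and O1–C2 in the right half, and C13'–C14' and C21'–C22' in the left half.
Enabling feature: C12' is the methyl-bearing sp2 carbon of an isolated (E)-trisubstituted alkene (C11'=C12'), and its neighbour C13' is a plain primary CH2. Both carbons can therefore first be bound to one boron atom, and this easily made C13'–B–C12' array is then contracted to C13'–C12' by a 1,2-metallate rearrangement, with boron leaving in the same flask.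
Left half, forward: a geraniol C10 unit and a farnesyl C15 unit are joined by sulfone alkylation (C21'–C22'). One carbon carrying boron is then added from bis(pinacolboryl)methane (C13'–C14') to give a C26 primary boronic ester.
Right half, forward: geranylgeraniol supplies C2–C4 and C1'–C11'. O1–C2 is formed by asymmetric allylic etherification with a bromophenol (ring A is bought), ring B closes at C4–C4a by hydroboration and intramolecular Suzuki–Miyaura coupling, and a masked terminal aldehyde is released and converted to a (Z)-2-iodoalkene.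
Union: the alkenyllithium from the (Z)-iodide and the boronic ester undergo a Zweifel olefination, followed by desilylation.
Stereochemistry: C2 (R) comes from the chiral palladium catalyst. Five (E)-alkenes are bought, C19'=C20' is fixed by (E)-selective SeO2 oxidation, and C11'=C12' (E) comes from a (Z)-selective iodo-Wittig step followed by the stereospecific geometry inversion of the key step.

Key step: step 18

Assumption: the (R,R) ligand is taken to give the (R) ether in step 14, by analogy with related (E)-trisubstituted allyl carbonates. If the sense proves opposite, the equally available (S,S) ligand is used and nothing else changes.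
Remark: the bromohydrin, oxirane and diol intermediates are epimer mixtures at the remote C11' carbon, and the coupled sulfone is racemic at its sulfonyl carbon. Both centres are erased later, so their SMILES leave them undefined.

Step 1
Reactants: 1 geraniol
Product: 2 geranyl tert-butyldimethylsilyl ether
Conditions: TBSCl, imidazole, CH2Cl2, 0 °C to rt
Reagents that add atoms: tert-butyldimethylsilyl chloride CC(C)(C)[Si](C)(C)Cl
Why: Imidazole-promoted silyl ether formation at the only hydroxyl group masks the later C14' oxygen through the carbanion and hydride steps.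

Step 2
Reactants: 2 geranyl tert-butyldimethylsilyl ether
Product: 3 (2E,6E)-8-(tert-butyldimethylsilyloxy)-2,6-dimethylocta-2,6-dien-1-ol
Conditions: SeO2 (cat.), t-BuOOH, CH2Cl2, 0 °C
Reagents that add atoms: tert-butyl hydroperoxide CC(C)(C)OO
Why: SeO2 allylic oxidation (ene reaction, then [2,3]-sigmatropic shift) should attack the more electron-rich distal isopropylidene group and oxidise its (E)-methyl group, which fixes the later C19'=C20' geometry.

Step 3
Reactants: 3 (2E,6E)-8-(tert-butyldimethylsilyloxy)-2,6-dimethylocta-2,6-dien-1-ol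
Product: 4 (2E,6E)-8-bromo-3,7-dimethylocta-2,6-dienyl tert-butyldimethylsilyl ether
Conditions: CBr4 (1.1 equiv), PPh3 (1.1 equiv), CH2Cl2, −20 °C
Reagents that add atoms: carbon tetrabromide BrC(Br)(Br)Br
Why: In this Appel reaction the free primary allylic alcohol is activated as its oxyphosphonium salt far faster than the silyl ether and is displaced by bromide without allylic transposition at low temperature.

Step 4
Reactants: 5 (2E,6E)-farnesyl bromide
Product: 6 (2E,6E)-farnesyl phenyl sulfone
Conditions: PhSO2Na, DMF, rt
Reagents that add atoms: sodium benzenesulfinate [Na+].[O-]S(=O)c1ccccc1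
Why: SN2 S-alkylation of the ambident sulfinate at the primary allylic carbon leaves both alkenes untouched.

Step 5
Reactants: 6 (2E,6E)-farnesyl phenyl sulfone; 4 (2E,6E)-8-bromo-3,7-dimethylocta-2,6-dienyl tert-butyldimethylsilyl ether
Product: 8 C25 sulfone (geranylfarnesyl TBS ether carrying PhSO2 on the former farnesyl C1; racemic there), via alpha-lithio sulfone 7 (not isolated)
Conditions: n-BuLi, THF/DMPU, −78 °C; then 4, −78 °C to −20 °C
Reagents that add atoms: none
Why: Alkylation of a sulfone-stabilised allyl anion, which reacts at its alpha carbon with the primary allylic bromide in SN2 fashion, forms C21'–C22' head to tail without touching any alkene geometry; the new sulfonyl-bearing centre is racemic and is erased in step 6.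

Step 6
Reactants: 8 C25 sulfone
Product: 9 (2E,6E,10E,14E)-geranylfarnesyl tert-butyldimethylsilyl ether
Conditions: PdCl2(dppp) (cat.), LiHBEt3, THF, 0 °C
Reagents that add atoms: none
Why: In this palladium-catalysed hydride desulfonylation of an allylic sulfone, zerovalent palladium ionises the C–S bond to a syn pi-allyl complex and hydride goes to the less substituted terminus, so the C23'=C24' alkene should stay in place and stay (E), while the allylic silyl ether is not ionised.

Step 7
Reactants: 9 (2E,6E,10E,14E)-geranylfarnesyl tert-butyldimethylsilyl ether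
Product: 10 (2E,6E,10E,14E)-geranylfarnesyl bromide
Conditions: Ph3PBr2, CH2Cl2, 0 °C to rt
Reagents that add atoms: triphenylphosphine dibromide BrP(Br)(c1ccccc1)(c1ccccc1)c1ccccc1
Why: In this direct conversion of a silyl ether into a bromide, the phosphonium centre takes the ether oxygen, bromide takes silicon, and a second bromide displaces Ph3PO at the primary allylic carbon under neutral conditions that should not isomerise the polyene.

Step 8
Reactants: 10 (2E,6E,10E,14E)-geranylfarnesyl bromide; 11 bis(pinacolboryl)methane
Product: 13 homogeranylfarnesyl pinacol boronate [2-((3E,7E,11E,15E)-4,8,12,16,20-pentamethylhenicosa-3,7,11,15,19-pentaenyl)-4,4,5,5-tetramethyl-1,3,2-dioxaborolane], via boryl-stabilised methylsodium 12 (not isolated)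
Conditions: NaOt-Bu, THF, rt
Reagents that add atoms: none
Why: In this alkoxide-induced deborylative alkylation of a geminal bis(boronate), tert-butoxide removes one boryl group and the boron-stabilised carbanion 12 displaces the primary allylic bromide at its unhindered alpha carbon, which adds C13' together with the boron atom needed in step 18.

Step 9
Reactants: 14 2,3-dimethylhydroquinone
Product: 15 5-bromo-2,3-dimethylbenzene-1,4-diol
Conditions: Br2 (1 equiv), AcOH/CHCl3, 0 °C
Reagents that add atoms: bromine BrBr
Why: Electrophilic aromatic bromination of an electron-rich arene whose two free positions are equivalent by symmetry should give a single monobromide with one equivalent of bromine.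

Step 10
Reactants: 15 5-bromo-2,3-dimethylbenzene-1,4-diol
Product: 16 2-bromo-5,6-dimethyl-4-(triisopropylsilyloxy)phenol
Conditions: TIPSCl (1 equiv), imidazole, DMF, 0 °C
Reagents that add atoms: triisopropylsilyl chloride CC(C)[Si](Cl)(C(C)C)C(C)C
Why: Silyl ether formation is differentiated by sterics, so the bulky chloride should take the hydroxyl flanked by H and CH3 and leave the one flanked by Br and CH3, which is the later O1.

Step 11
Reactants: 17 (2E,6E,10E)-geranylgeraniol
Product: 18 (2E,6E,10E)-geranylgeranyl methyl carbonate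
Conditions: ClCO2Me, pyridine, CH2Cl2, 0 °C
Reagents that add atoms: methyl chloroformate COC(=O)Cl
Why: Acylation of the primary allylic alcohol with a chloroformate installs a leaving group that releases its own base (methoxide) in step 14.

Step 12
Reactants: 18 (2E,6E,10E)-geranylgeranyl methyl carbonate
Product: 19 (2E,6E,10E)-14-bromo-15-hydroxy-3,7,11,15-tetramethylhexadeca-2,6,10-trienyl methyl carbonate (racemic)
Conditions: NBS (1 equiv), THF/H2O, 0 °C
Reagents that add atoms: N-bromosuccinimide O=C1CCC(=O)N1Br; water O
Why: In this terminal-selective bromohydrin formation of an oligoprenyl chain in a water-rich medium, the coiled chain exposes the terminal isopropylidene group, the C2=C3 alkene is deactivated by the carbonate, and water opens the bromonium ion at the tertiary carbon; the new centre is racemic and is erased in step 16.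

Step 13
Reactants: 19 bromohydrin
Product: 20 (2E,6E,10E)-14,15-epoxy-3,7,11,15-tetramethylhexadeca-2,6,10-trienyl methyl carbonate (racemic)
Conditions: DBU, CH2Cl2, rt
Reagents that add atoms: none
Why: Intramolecular Williamson-type closure (3-exo-tet) with a non-nucleophilic base avoids transesterification of the methyl carbonate and gives an oxirane that serves as a masked aldehyde able to tolerate steps 14 and 15.

Step 14
Reactants: 16 2-bromo-5,6-dimethyl-4-(triisopropylsilyloxy)phenol; 20 epoxy carbonate
Product: 21 (R)-tertiary allyl aryl ether [aryl ether of (3R,6E,10E)-14,15-epoxy-3,7,11,15-tetramethylhexadeca-1,6,10-trien-3-ol with phenol 16]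
Conditions: Pd2(dba)3·CHCl3 (cat.), (R,R)-DACH-phenyl ligand [N,N'-((1R,2R)-cyclohexane-1,2-diyl)bis(2-diphenylphosphinobenzamide)] (cat.), CH2Cl2, 0 °C to rt
Reagents that add atoms: none
Why: In this asymmetric Tsuji–Trost allylic etherification, zerovalent palladium ionises the carbonate, the released methoxide deprotonates 16, and the phenoxide attacks the more substituted terminus of the pi-allyl complex, whose enantiotopic faces are distinguished by the chiral pocket of the ligand, which sets C2 as (R); the aryl bromide and the isolated oxirane are not touched at this temperature.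

Step 15
Reactants: 21 (R)-tertiary allyl aryl ether
Product: 23 (2R)-chroman oxirane (6-O-TIPS-11',12'-epoxy-11',12'-dihydro-gamma-tocotrienol), via B-alkyl-9-BBN adduct 22 (not isolated)
Conditions: 9-BBN, THF, 0 °C to rt; then PdCl2(dppf)·CH2Cl2 (cat.), Cs2CO3, DMF/H2O, 50 °C
Reagents that add atoms: none
Why: Hydroboration with 9-BBN selects the monosubstituted vinyl group over the trisubstituted alkenes, and the intramolecular B-alkyl Suzuki–Miyaura coupling closes ring B at C4–C4a as a six-membered ring without touching the C2–O1 bond, so C2 keeps its configuration.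

Step 16
Reactants: 23 (2R)-chroman oxirane
Product: 25 (4E,8E)-4,8-dimethyl-11-[(2R)-2,7,8-trimethyl-6-(triisopropylsilyloxy)chroman-2-yl]undeca-4,8-dienal, via vicinal diol 24 (not isolated)
Conditions: H5IO6, THF/H2O, 0 °C
Reagents that add atoms: none
Why: Acid-mediated oxirane hydrolysis followed by Malaprade glycol cleavage in one flask removes the terminal C3 unit as acetone and reveals the C11' aldehyde, while the trisubstituted alkenes and both aryl ethers should be inert to H5IO6 at 0 °C.

Step 17
Reactants: 25 aldehyde; 26 ethyltriphenylphosphonium iodide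
Product: 30 (2Z,6E,10E)-2-iodo-6,10-dimethyl-13-[(2R)-2,7,8-trimethyl-6-(triisopropylsilyloxy)chroman-2-yl]trideca-2,6,10-triene, via ethylidene ylide 27 (not isolated), via iodoethylphosphonium iodide 28 (not isolated), via iodo ylide 29 (not isolated)
Conditions: 26, n-BuLi, THF, rt; I2, THF, −78 °C; NaN(SiMe3)2, −20 °C; then 25, −78 °C to −20 °C
Reagents that add atoms: iodine [I][I]
Why: In this Wittig olefination with an alpha-iodo ylide (Stork–Zhao type), the non-stabilised ylide 29 reacts under kinetic control and should place iodine cis to C10', giving the (Z)-2-iodoalkene that the inversion in step 18 requires.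

Step 18
Reactants: 30 (Z)-alkenyl iodide; 13 homogeranylfarnesyl pinacol boronate
Product: 34 6-O-triisopropylsilyl plastochromanol 8, via alkenyllithium 31 (not isolated), via lithium boronate 32 (not isolated), via beta-iodo boronic ester 33 (not isolated)
Conditions: 30, t-BuLi (2 equiv), Et2O, −78 °C; 13, THF, −78 °C to 0 °C; I2 (1.1 equiv), THF, −78 °C; NaOMe, MeOH, −78 °C to rt
Reagents that add atoms: none
Why: Iodine–lithium exchange with retention turns 30 into the configurationally stable alkenyllithium 31 (lithium cis to C10'), which adds to the empty p orbital of the primary boronic ester 13 and ties both halves to one boron atom in the tetracoordinate boronate 32. Iodine attacks the boron-activated C11'=C12' alkene, and the C13' methylene migrates from boron to C12' antiperiplanar to the breaking C12'–I bond of the iodonium ion (1,2-metallate rearrangement), which forms the C12'–C13' bond in 33. Methoxide then binds boron and triggers anti elimination of boron and iodide, so the boron tether and the iodine leave in the same flask. The closest known reaction type is the Zweifel olefination of pinacol boronic esters with alkenyllithium reagents. No ring is closed and no stereocentre remains, because the two transient centres C11' and C12' of 33 are erased; anti migration followed by anti elimination inverts the alkene geometry, so boron cis to C10' in 32 becomes C13' trans to C10', the (E)-alkene. The step needs attack at one alkene among eight and migration of carbon rather than oxygen: the negative charge on boron makes C11'=C12' by far the most nucleophilic alkene at −78 °C with about one equivalent of iodine, the pinacol oxygens do not migrate, and the TIPS ether keeps ring A from being oxidised or iodinated.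

Step 19
Reactants: 34 6-O-triisopropylsilyl plastochromanol 8
Product: 35 plastochromanol 8
Conditions: TBAF, AcOH, THF, 0 °C
Reagents that add atoms: none
Why: Fluoride-induced cleavage of the aryl silyl ether is buffered with acetic acid so that the oxidation-prone phenoxide is protonated at once, and the alkenes and C2 are not affected.

Compound list
1 | geraniol | CC(C)=CCC/C(C)=C/CO | starting material
2 | geranyl tert-butyldimethylsilyl ether | CC(C)=CCC/C(C)=C/CO[Si](C)(C)C(C)(C)C | intermediate
3 | (2E,6E)-8-(tert-butyldimethylsilyloxy)-2,6-dimethylocta-2,6-dien-1-ol | OC/C(C)=C/CC/C(C)=C/CO[Si](C)(C)C(C)(C)C | intermediate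
4 | (2E,6E)-8-bromo-3,7-dimethylocta-2,6-dienyl tert-butyldimethylsilyl ether | BrC/C(C)=C/CC/C(C)=C/CO[Si](C)(C)C(C)(C)C | intermediate
5 | (2E,6E)-farnesyl bromide | CC(C)=CCC/C(C)=C/CC/C(C)=C/CBr | starting material
6 | (2E,6E)-farnesyl phenyl sulfone | CC(C)=CCC/C(C)=C/CC/C(C)=C/CS(=O)(=O)c1ccccc1 | intermediate
7 | alpha-lithio farnesyl phenyl sulfone | CC(C)=CCC/C(C)=C/CC/C(C)=C/C([Li])S(=O)(=O)c1ccccc1 | intermediate
8 | C25 sulfone, racemic at the sulfonyl carbon | CC(C)=CCC/C(C)=C/CC/C(C)=C/C(C/C(C)=C/CC/C(C)=C/CO[Si](C)(C)C(C)(C)C)S(=O)(=O)c1ccccc1 | intermediate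
9 | (2E,6E,10E,14E)-geranylfarnesyl tert-butyldimethylsilyl ether | CC(C)=CCC/C(C)=C/CC/C(C)=C/CC/C(C)=C/CC/C(C)=C/CO[Si](C)(C)C(C)(C)C | intermediate
10 | (2E,6E,10E,14E)-geranylfarnesyl bromide | CC(C)=CCC/C(C)=C/CC/C(C)=C/CC/C(C)=C/CC/C(C)=C/CBr | intermediate
11 | bis(pinacolboryl)methane | CC1(C)OB(CB2OC(C)(C)C(C)(C)O2)OC1(C)C | starting material
12 | (pinacolboryl)methylsodium | [Na]CB1OC(C)(C)C(C)(C)O1 | intermediate
13 | homogeranylfarnesyl pinacol boronate | CC(C)=CCC/C(C)=C/CC/C(C)=C/CC/C(C)=C/CC/C(C)=C/CCB1OC(C)(C)C(C)(C)O1 | intermediate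
14 | 2,3-dimethylhydroquinone | Cc1c(O)ccc(O)c1C | starting material
15 | 5-bromo-2,3-dimethylbenzene-1,4-diol | Cc1c(O)cc(Br)c(O)c1C | intermediate
16 | 2-bromo-5,6-dimethyl-4-(triisopropylsilyloxy)phenol | Cc1c(O[Si](C(C)C)(C(C)C)C(C)C)cc(Br)c(O)c1C | intermediate
17 | (2E,6E,10E)-geranylgeraniol | CC(C)=CCC/C(C)=C/CC/C(C)=C/CC/C(C)=C/CO | starting material
18 | (2E,6E,10E)-geranylgeranyl methyl carbonate | CC(C)=CCC/C(C)=C/CC/C(C)=C/CC/C(C)=C/COC(=O)OC | intermediate
19 | 14-bromo-15-hydroxy carbonate (racemic) | CC(C)(O)C(Br)CC/C(C)=C/CC/C(C)=C/CC/C(C)=C/COC(=O)OC | intermediate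
20 | 14,15-epoxy carbonate (racemic) | CC1(C)OC1CC/C(C)=C/CC/C(C)=C/CC/C(C)=C/COC(=O)OC | intermediate
21 | (R)-tertiary allyl aryl ether (epimers at the oxirane carbon) | CC1(C)OC1CC/C(C)=C/CC/C(C)=C/CC[C@](Oc1c(Br)cc(O[Si](C(C)C)(C(C)C)C(C)C)c(C)c1C)(C)C=C | intermediate
22 | B-alkyl-9-BBN adduct of 21 | CC1(C)OC1CC/C(C)=C/CC/C(C)=C/CC[C@](Oc1c(Br)cc(O[Si](C(C)C)(C(C)C)C(C)C)c(C)c1C)(C)CCB1C2CCCC1CCC2 | intermediate
23 | (2R)-chroman oxirane (epimers at the oxirane carbon) | CC1(C)OC1CC/C(C)=C/CC/C(C)=C/CC[C@]1(C)CCc2cc(O[Si](C(C)C)(C(C)C)C(C)C)c(C)c(C)c2O1 | intermediate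
24 | (2R)-chroman 11',12'-diol (epimers at C11') | CC(C)(O)C(O)CC/C(C)=C/CC/C(C)=C/CC[C@]1(C)CCc2cc(O[Si](C(C)C)(C(C)C)C(C)C)c(C)c(C)c2O1 | intermediate
25 | (2R)-chroman C11' aldehyde | O=CCC/C(C)=C/CC/C(C)=C/CC[C@]1(C)CCc2cc(O[Si](C(C)C)(C(C)C)C(C)C)c(C)c(C)c2O1 | intermediate
26 | ethyltriphenylphosphonium iodide | CC[P+](c1ccccc1)(c1ccccc1)c1ccccc1.[I-] | starting material
27 | ethylidenetriphenylphosphorane | CC=P(c1ccccc1)(c1ccccc1)c1ccccc1 | intermediate
28 | (1-iodoethyl)triphenylphosphonium iodide | CC([I])[P+](c1ccccc1)(c1ccccc1)c1ccccc1.[I-] | intermediate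
29 | (1-iodoethylidene)triphenylphosphorane | CC([I])=P(c1ccccc1)(c1ccccc1)c1ccccc1 | intermediate
30 | (Z)-alkenyl iodide, iodine on C12' cis to C10' | C/C([I])=C/CC/C(C)=C/CC/C(C)=C/CC[C@]1(C)CCc2cc(O[Si](C(C)C)(C(C)C)C(C)C)c(C)c(C)c2O1 | intermediate
31 | alkenyllithium, lithium on C12' cis to C10' | C/C([Li])=C/CC/C(C)=C/CC/C(C)=C/CC[C@]1(C)CCc2cc(O[Si](C(C)C)(C(C)C)C(C)C)c(C)c(C)c2O1 | intermediate
32 | lithium alkyl(alkenyl)pinacol boronate, boron cis to C10' | [Li+].CC(C)=CCC/C(C)=C/CC/C(C)=C/CC/C(C)=C/CC/C(C)=C/CC[B-]1(OC(C)(C)C(C)(C)O1)/C(C)=C\CC/C(C)=C/CC/C(C)=C/CC[C@]1(C)CCc2cc(O[Si](C(C)C)(C(C)C)C(C)C)c(C)c(C)c2O1 | intermediate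
33 | beta-iodo boronic ester (one relative configuration at C11'/C12' from anti addition, formed on both alkene faces) | CC(C)=CCC/C(C)=C/CC/C(C)=C/CC/C(C)=C/CC/C(C)=C/CCC(C)(B1OC(C)(C)C(C)(C)O1)C([I])CC/C(C)=C/CC/C(C)=C/CC[C@]1(C)CCc2cc(O[Si](C(C)C)(C(C)C)C(C)C)c(C)c(C)c2O1 | intermediate
34 | 6-O-triisopropylsilyl plastochromanol 8 | CC(C)=CCC/C(C)=C/CC/C(C)=C/CC/C(C)=C/CC/C(C)=C/CC/C(C)=C/CC/C(C)=C/CC/C(C)=C/CC[C@]1(C)CCc2cc(O[Si](C(C)C)(C(C)C)C(C)C)c(C)c(C)c2O1 | intermediate
35 | plastochromanol 8 | CC(C)=CCC/C(C)=C/CC/C(C)=C/CC/C(C)=C/CC/C(C)=C/CC/C(C)=C/CC/C(C)=C/CC/C(C)=C/CC[C@]1(C)CCc2cc(O)c(C)c(C)c2O1 | target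

Total step count: 19.
Longest linear sequence: 9 steps (17 to 35 through steps 11–19). The line from 1 through steps 1–3, 5–8, 18 and 19 is equally long.

Steps most likely to fail

Step 14. The phenoxide is flanked by Br and CH3, so it may attack the less substituted allyl terminus. A slow reaction may also allow re-ionisation of the tertiary ether, with loss of regiochemical and enantiomeric purity, and facial selectivity may be poor.
The fallback sets out from 20 and returns at 21, taking the stereocentre from a reagent-controlled epoxidation and a stereospecific C–O bond formation.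
- Methanolysis of the carbonate (K2CO3, MeOH) should give 14,15-epoxygeranylgeraniol F1.
- Sharpless asymmetric epoxidation (Ti(OiPr)4, L-(+)-diethyl tartrate, t-BuOOH, 4 Å molecular sieves, CH2Cl2, −20 °C) should give the (2S,3S)-2,3:14,15-bis-epoxy alcohol F2.
- Hydroxyl-directed opening with phenol 16 and Ti(OiPr)4 at the tertiary C3, with inversion, should give the (2S,3R)-3-aryloxy-1,2-diol F3.
- 1,1'-Thiocarbonyldiimidazole should give the cyclic thiocarbonate F4.
- Corey–Winter olefination with 1,3-dimethyl-2-phenyl-1,3,2-diazaphospholidine at 40 °C should give 21.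

Step 18. The alpha-methyl alkenyllithium is hindered, so boronate formation may be incomplete. The alkenyllithium may also be protonated early, or iodine may be consumed by the isolated alkenes.
The fallback sets out from 25 and 13 and returns at 34. It replaces the boron 1,2-shift (inversion) by a palladium cross-coupling (retention) on the opposite iodide geometry.
- Ohira–Bestmann homologation of 25 (dimethyl (1-diazo-2-oxopropyl)phosphonate, K2CO3, MeOH) should give the terminal alkyne F5.
- n-BuLi then MeI should give the 2-alkyne F6.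
- Hydrozirconation with excess Cp2Zr(H)Cl (THF, 40 °C, equilibration to the less hindered C12' zirconium), then iodine, should give the (E)-2-iodoalkene F7.
- KHF2 in MeOH/H2O should turn 13 into the potassium alkyltrifluoroborate F8.
- Suzuki–Miyaura coupling of F7 and F8 (PdCl2(dppf)·CH2Cl2, Cs2CO3, THF/H2O, reflux) should give 34.

Step 17. Iodination of the ylide may scramble, (Z)-selectivity may erode, or the aldehyde may convert poorly.
The fallback sets out from 25 and returns at 31, building the geometry by site-selective cross-coupling instead of olefination.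
- Corey–Fuchs dibromoolefination (CBr4, PPh3, CH2Cl2, 0 °C) should give the 1,1-dibromoalkene F9.
- A trans-selective Negishi monomethylation (MeZnCl, PdCl2(DPEphos), THF, 0 °C) replaces the bromine trans to C10' and should give the (Z)-2-bromoalkene F10.
- Bromine–lithium exchange (t-BuLi, Et2O, −78 °C) should then give 31.

Further compounds
F1 | step 14 | 14,15-epoxygeranylgeraniol (racemic oxirane) | CC1(C)OC1CC/C(C)=C/CC/C(C)=C/CC/C(C)=C/CO
F2 | step 14 | (2S,3S)-2,3:14,15-bis-epoxy alcohol | OC[C@@H]1O[C@@]1(C)CC/C=C(C)/CC/C=C(C)/CCC1OC1(C)C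
F3 | step 14 | (2S,3R)-3-aryloxy-1,2-diol | CC1(C)OC1CC/C(C)=C/CC/C(C)=C/CC[C@](Oc1c(Br)cc(O[Si](C(C)C)(C(C)C)C(C)C)c(C)c1C)(C)[C@@H](O)CO
F4 | step 14 | cyclic thiocarbonate of F3 | CC1(C)OC1CC/C(C)=C/CC/C(C)=C/CC[C@](Oc1c(Br)cc(O[Si](C(C)C)(C(C)C)C(C)C)c(C)c1C)(C)[C@@H]1COC(=S)O1
F5 | step 18 | terminal alkyne | C#CCC/C(C)=C/CC/C(C)=C/CC[C@]1(C)CCc2cc(O[Si](C(C)C)(C(C)C)C(C)C)c(C)c(C)c2O1
F6 | step 18 | 2-alkyne | CC#CCC/C(C)=C/CC/C(C)=C/CC[C@]1(C)CCc2cc(O[Si](C(C)C)(C(C)C)C(C)C)c(C)c(C)c2O1
F7 | step 18 | (E)-2-iodoalkene, iodine trans to C10' | C/C([I])=C\CC/C(C)=C/CC/C(C)=C/CC[C@]1(C)CCc2cc(O[Si](C(C)C)(C(C)C)C(C)C)c(C)c(C)c2O1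
F8 | step 18 | potassium homogeranylfarnesyltrifluoroborate | CC(C)=CCC/C(C)=C/CC/C(C)=C/CC/C(C)=C/CC/C(C)=C/CC[B-](F)(F)F.[K+]
F9 | step 17 | 1,1-dibromoalkene | BrC(Br)=CCC/C(C)=C/CC/C(C)=C/CC[C@]1(C)CCc2cc(O[Si](C(C)C)(C(C)C)C(C)C)c(C)c(C)c2O1
F10 | step 17 | (Z)-2-bromoalkene, bromine cis to C10' | C/C(Br)=C/CC/C(C)=C/CC/C(C)=C/CC[C@]1(C)CCc2cc(O[Si](C(C)C)(C(C)C)C(C)C)c(C)c(C)c2O1
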